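## Retrosynthetic overview

- **Feature:** ring B is numbered C1' O-aryl, C2' OH, C3' Me, C4' OMe, C5' Ac, C6' OH. The triad C2'(OH)–C3'(Me)–C4'(OMe) is what a ketene carbon leaves behind after it is joined to 1-methoxypropyne. The neighbouring ether carbon C1' can be the sp3 carbon of a cyclobutenone.
- **Key disconnection:** ring B is opened along C2'–C3', C4'–C5' and C1'–C2' into 1-methoxypropyne and a 4-aryloxy-3-benzyloxycyclobutenone. Ring B is therefore grown around the ether carbon, and no crowded arene is ever O-arylated.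
- **Cyclobutenone:** it goes back to the (2+2) addition of the ring A aryloxyketene to benzyloxyethyne. The ketene goes back to O-alkylation of the ring A phenol with tert-butyl bromoacetate.
- **Mask:** an aryloxyketene with an ortho acetyl group would add to its own carbonyl (β-lactone, then benzofuran). The acetyl/C3–OH pair of ring A therefore travels as a 3-methyl-1,2-benzisoxazole. Hydrogenolysis opens it together with the benzyl ether, and the C5' acetyl group is added last by Friedel–Crafts acylation.
- **Ring order:** ring A (bought as 2-methylphloroglucinol), isoxazole ring (mask), four-membered ring, ring B.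

Key step: step 12

Remark: ring A is numbered from its ether carbon (C1 O-aryl, C2 Ac, C3 OH, C4 Me, C5 OMe, C6 H), and Ar stands for 6-methoxy-3,7-dimethyl-1,2-benzoxazol-4-yl (masked ring A). The target is achiral, and the stereocentres of the racemic compounds 18, 23 and 25 are erased in step 12. 1-Methoxypropyne is made because its supply is taken to be uncertain.

## Route

Step 1
Reactants: 1 2-methylphloroglucinol (2-methylbenzene-1,3,5-triol)
Product: 2 1-(2,4,6-trihydroxy-3-methylphenyl)ethanone
Conditions: Ac2O (1.0 equiv), BF3·OEt2, rt → 60 °C; then H2O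
Reagents that add atoms: acetic anhydride, CC(=O)OC(C)=O
Why: Friedel–Crafts C-acylation of a phloroglucinol, in which the two free ring carbons of 1 are equivalent and the first acetyl group, complexed by BF3, slows a second acylation.

Step 2
Reactants: 2 1-(2,4,6-trihydroxy-3-methylphenyl)ethanone
Product: 3 1-(2,6-dihydroxy-4-methoxy-3-methylphenyl)ethanone
Conditions: Me2SO4 (1.0 equiv), K2CO3 (1.0 equiv), acetone, reflux
Reagents that add atoms: dimethyl sulfate, COS(=O)(=O)OC
Why: Williamson-type O-methylation with one equivalent of reagent should take the most acidic hydroxyl, the one para to the acetyl group, because the two ortho hydroxyls are held back by hydrogen bonding to the carbonyl oxygen.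

Step 3
Reactants: 3 1-(2,6-dihydroxy-4-methoxy-3-methylphenyl)ethanone; 4 tert-butyl bromoacetate
Product: 5 tert-butyl 2-(2-acetyl-3-hydroxy-5-methoxy-4-methylphenoxy)acetate
Conditions: K2CO3 (1.1 equiv), acetone, reflux
Reagents that add atoms: none
Why: Williamson ether synthesis at the ortho hydroxyl that lies next to C–H, since the other one is squeezed between methyl and acetyl and keeps the chelate, and K2CO3 in acetone is too weak to start the aldol closure of the aryloxyacetate onto the acetyl group.

Step 4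
Reactants: 5 tert-butyl 2-(2-acetyl-3-hydroxy-5-methoxy-4-methylphenoxy)acetate
Product: 6 tert-butyl 2-{3-hydroxy-2-[(1E)-1-(hydroxyimino)ethyl]-5-methoxy-4-methylphenoxy}acetate
Conditions: NH2OH·HCl, NaOAc, EtOH–H2O, reflux
Reagents that add atoms: hydroxylamine hydrochloride, Cl.NO
Why: Oxime condensation, in which the phenol O–H···N hydrogen bond favours the (E)-oxime (N–OH anti to the ring) that the next step needs, and the bulky tert-butyl ester resists hydroxylamine.

Step 5
Reactants: 6 tert-butyl 2-{3-hydroxy-2-[(1E)-1-(hydroxyimino)ethyl]-5-methoxy-4-methylphenoxy}acetate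
Product: 7 tert-butyl 2-[(6-methoxy-3,7-dimethyl-1,2-benzoxazol-4-yl)oxy]acetate
Conditions: PPh3, DIAD, THF, 0 °C → rt
Reagents that add atoms: none
Why: Mitsunobu cyclodehydration of an o-hydroxyaryl ketoxime, in which the oxime oxygen leaves as an oxyphosphonium group and the phenol oxygen displaces it at nitrogen (five-membered N–O closure), so that the acetyl/hydroxyl pair becomes an aromatic ring with no carbonyl group for a ketene to attack.

Step 6
Reactants: 7 tert-butyl 2-[(6-methoxy-3,7-dimethyl-1,2-benzoxazol-4-yl)oxy]acetate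
Product: 8 2-[(6-methoxy-3,7-dimethyl-1,2-benzoxazol-4-yl)oxy]acetic acid
Conditions: TFA–CH2Cl2 (1:1), rt
Reagents that add atoms: none
Why: Acidolysis of a tert-butyl ester by loss of isobutene, to which the aryl ethers and the 3-substituted benzisoxazole are inert.

Step 7
Reactants: 8 2-[(6-methoxy-3,7-dimethyl-1,2-benzoxazol-4-yl)oxy]acetic acid
Product: 9 2-[(6-methoxy-3,7-dimethyl-1,2-benzoxazol-4-yl)oxy]acetyl chloride
Conditions: (COCl)2, cat. DMF, CH2Cl2, 0 °C → rt; concentrate
Reagents that add atoms: oxalyl chloride, O=C(Cl)C(=O)Cl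
Why: Acid chloride formation under chloroiminium (Vilsmeier-type) catalysis, with no other group in 8 that reacts with oxalyl chloride.

Step 8
Reactants: 10 benzyl alcohol; 11 trichloroethylene
Product: 13 {[(E)-1,2-dichloroethenyl]oxy}methylbenzene, via dichloroethyne 12 (not isolated)
Conditions: KH (1.2 equiv), THF, 0 °C; then 11, −50 °C → rt
Reagents that add atoms: none
Why: Elimination–addition, in which the alkoxide takes HCl from 11 to give 12 and anti addition of benzyl oxide and a proton across the triple bond sets the (E) geometry of the dichlorovinyl ether.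

Step 9
Reactants: 13 {[(E)-1,2-dichloroethenyl]oxy}methylbenzene
Product: 16 (ethynyloxy)methylbenzene (benzyloxyethyne), via benzyl chloroethynyl ether 14 (not isolated), via lithium benzyloxyacetylide 15 (not isolated)
Conditions: n-BuLi (2.2 equiv), Et2O, −78 → −40 °C; H2O, −78 → 0 °C; kept as a cold Et2O solution
Reagents that add atoms: none
Why: β-Elimination of LiCl after vinyl deprotonation gives 14, chlorine–lithium exchange gives 15 and cold protonation gives 16, which is handled below room temperature because benzyl ynol ethers rearrange sigmatropically near 60 °C.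

Step 10
Reactants: 9 2-[(6-methoxy-3,7-dimethyl-1,2-benzoxazol-4-yl)oxy]acetyl chloride; 16 benzyloxyethyne
Product: 18 3-(benzyloxy)-4-[(6-methoxy-3,7-dimethyl-1,2-benzoxazol-4-yl)oxy]cyclobut-2-en-1-one (racemic), via aryloxyketene 17 (not isolated)
Conditions: 16 (2 equiv), Et3N (1.2 equiv), CH2Cl2, slow addition of 9, 0 °C → rt
Reagents that add atoms: none
Why: Ketene–ynol ether (2+2) cycloaddition, in which Et3N dehydrochlorinates 9 to 17 and the nucleophilic terminal carbon of 16 bonds to the ketene carbonyl carbon, so that the benzyloxy carbon lies next to the aryloxy-bearing sp3 carbon, whose configuration is uncontrolled and irrelevant.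

Step 11
Reactants: 19 2-chloro-1,1-dimethoxyethane (chloroacetaldehyde dimethyl acetal)
Product: 21 1-methoxyprop-1-yne, via sodium methoxyacetylide 20 (not isolated)
Conditions: NaNH2 (3 equiv), liq. NH3, −33 °C; MeI; H2O, pentane, fractional distillation
Reagents that add atoms: iodomethane, CI
Why: Twofold base-induced elimination (MeOH, then HCl) from a chloroacetal gives the alkoxyacetylide 20, which is C-methylated in the same flask, the standard liquid-ammonia route to 1-alkoxyalk-1-ynes.

Step 12
Reactants: 18 3-(benzyloxy)-4-(aryloxy)cyclobut-2-en-1-one (racemic); 21 1-methoxyprop-1-yne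
Product: 26 3-(benzyloxy)-5-methoxy-2-[(6-methoxy-3,7-dimethyl-1,2-benzoxazol-4-yl)oxy]-6-methylphenol, via aryloxy vinylketene 22 (not isolated), via vinylcyclobutenone 23 (not isolated), via dienylketene 24 (not isolated), via cyclohexadienone 25 (not isolated)
Conditions: 21 (3 equiv), degassed toluene, sealed tube, 80 °C then 110 °C
Reagents that add atoms: none
Why: Danheiser benzannulation, a four-stage pericyclic cascade: conrotatory 4π opening of the C1–C4 bond of 18, with the aryloxy donor turning outward, gives vinylketene 22, and the methyl-bearing (nucleophilic) carbon of ynol ether 21 attacks its ketene carbon, so that the (2+2) addition forms C2'–C3' and C4'–C5' and gives vinylcyclobutenone 23. Reversible 4π opening of 23 gives dienylketene 24, and the isomer with the vinyl arm turned inward closes ring B by disrotatory 6π electrocyclisation between the ketene carbon and the aryloxy-bearing terminus (C1'–C2'), after which dienone 25 enolises to phenol 26. The closest known reaction type is the thermal annulation of 3-substituted cyclobutenones with alkoxy- and silyloxyalkynes to resorcinol monoethers, and 4-oxygenated cyclobutenones are known to open readily with the oxygen outward. No stereocentre survives, since the centres of racemic 18, 23 and 25 are all erased on aromatisation. The one selectivity needed is the orientation of the ketene–alkyne addition, and the polarisation of 21 secures it, which puts the methyl group between hydroxyl and methoxy and leaves the three new ring B oxygens different from birth (free OH, OMe, OBn). Excess 21 should outrun ketene dimerisation and acylation of 26, and the benzisoxazole offers the ketenes neither a carbonyl group nor an acidic hydrogen.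

Step 13
Reactants: 26 3-(benzyloxy)-5-methoxy-2-[(6-methoxy-3,7-dimethyl-1,2-benzoxazol-4-yl)oxy]-6-methylphenol
Product: 28 1-[2-(2,6-dihydroxy-4-methoxy-3-methylphenoxy)-6-hydroxy-4-methoxy-3-methylphenyl]ethanone, via hydroxyaryl ketimine 27 (not isolated)
Conditions: H2 (1 atm), 10% Pd/C, EtOAc–EtOH, rt; filter; 1 M HCl, THF, 50 °C
Reagents that add atoms: water, O
Why: Catalytic hydrogenolysis cleaves the benzyl ether and the weak N–O bond of the benzisoxazole to the hindered, hydrogen-bonded ketimine 27, and aqueous acid hydrolyses this imine to the ring A acetyl group next to its C3 hydroxyl.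

Step 14
Reactants: 28 1-[2-(2,6-dihydroxy-4-methoxy-3-methylphenoxy)-6-hydroxy-4-methoxy-3-methylphenyl]ethanone
Product: 29 leprolomin
Conditions: Ac2O (1.1 equiv), BF3·OEt2, 0 °C → rt (50 °C if needed); then H2O–MeOH, reflux
Reagents that add atoms: acetic anhydride, CC(=O)OC(C)=O
Why: Friedel–Crafts C-acylation with Fries-type equilibration of any O-acetate, directed to C5' as the only free carbon of the phloroglucinol-like ring B (ortho to C6'–OH and C4'–OMe, para to C2'–OH), while the lone C6–H of ring A is deactivated by the BF3-complexed acetyl group.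

## Compound list

| No. | Name | SMILES | Role |
|---|---|---|---|
| 1 | 2-methylphloroglucinol | Cc1c(O)cc(O)cc1O | starting material |
| 2 | 1-(2,4,6-trihydroxy-3-methylphenyl)ethanone | CC(=O)c1c(O)cc(O)c(C)c1O | intermediate |
| 3 | 1-(2,6-dihydroxy-4-methoxy-3-methylphenyl)ethanone | CC(=O)c1c(O)cc(OC)c(C)c1O | intermediate |
| 4 | tert-butyl bromoacetate | CC(C)(C)OC(=O)CBr | starting material |
| 5 | tert-butyl 2-(2-acetyl-3-hydroxy-5-methoxy-4-methylphenoxy)acetate | CC(=O)c1c(OCC(=O)OC(C)(C)C)cc(OC)c(C)c1O | intermediate |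
| 6 | tert-butyl 2-{3-hydroxy-2-[(1E)-1-(hydroxyimino)ethyl]-5-methoxy-4-methylphenoxy}acetate | C/C(=N\O)c1c(OCC(=O)OC(C)(C)C)cc(OC)c(C)c1O | intermediate |
| 7 | tert-butyl 2-[(6-methoxy-3,7-dimethyl-1,2-benzoxazol-4-yl)oxy]acetate | Cc1noc2c(C)c(OC)cc(OCC(=O)OC(C)(C)C)c12 | intermediate |
| 8 | 2-[(6-methoxy-3,7-dimethyl-1,2-benzoxazol-4-yl)oxy]acetic acid | Cc1noc2c(C)c(OC)cc(OCC(=O)O)c12 | intermediate |
| 9 | 2-[(6-methoxy-3,7-dimethyl-1,2-benzoxazol-4-yl)oxy]acetyl chloride | Cc1noc2c(C)c(OC)cc(OCC(=O)Cl)c12 | intermediate |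
| 10 | benzyl alcohol | OCc1ccccc1 | starting material |
| 11 | trichloroethylene | ClC=C(Cl)Cl | starting material |
| 12 | dichloroethyne | ClC#CCl | intermediate |
| 13 | {[(E)-1,2-dichloroethenyl]oxy}methylbenzene | Cl/C=C(/Cl)OCc1ccccc1 | intermediate |
| 14 | [(chloroethynyl)oxy]methylbenzene | ClC#COCc1ccccc1 | intermediate |
| 15 | lithium benzyloxyacetylide | [Li]C#COCc1ccccc1 | intermediate |
| 16 | (ethynyloxy)methylbenzene (benzyloxyethyne) | C#COCc1ccccc1 | intermediate |
| 17 | 2-(ArO)ethen-1-one (aryloxyketene) | Cc1noc2c(C)c(OC)cc(OC=C=O)c12 | intermediate |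
| 18 | 3-(benzyloxy)-4-[(6-methoxy-3,7-dimethyl-1,2-benzoxazol-4-yl)oxy]cyclobut-2-en-1-one, racemic | O=C1C=C(OCc2ccccc2)C1Oc1cc(OC)c(C)c2onc(C)c12 | intermediate |
| 19 | 2-chloro-1,1-dimethoxyethane | COC(CCl)OC | starting material |
| 20 | sodium methoxyacetylide | [Na]C#COC | intermediate |
| 21 | 1-methoxyprop-1-yne | CC#COC | intermediate |
| 22 | (3Z)-4-(ArO)-3-(benzyloxy)buta-1,3-dien-1-one | O=C=C/C(OCc1ccccc1)=C/Oc1cc(OC)c(C)c2onc(C)c12 | intermediate |
| 23 | 4-[(Z)-2-(ArO)-1-(benzyloxy)ethenyl]-3-methoxy-2-methylcyclobut-2-en-1-one, racemic | O=C1C(C)=C(OC)C1/C(OCc1ccccc1)=C/Oc1cc(OC)c(C)c2onc(C)c12 | intermediate |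
| 24 | (3E,5Z)-6-(ArO)-5-(benzyloxy)-3-methoxy-2-methylhexa-1,3,5-trien-1-one | O=C=C(C)/C(OC)=C\C(OCc1ccccc1)=C\Oc1cc(OC)c(C)c2onc(C)c12 | intermediate |
| 25 | 6-(ArO)-5-(benzyloxy)-3-methoxy-2-methylcyclohexa-2,4-dien-1-one, racemic | O=C1C(C)=C(OC)C=C(OCc2ccccc2)C1Oc1cc(OC)c(C)c2onc(C)c12 | intermediate |
| 26 | 3-(benzyloxy)-5-methoxy-2-[(6-methoxy-3,7-dimethyl-1,2-benzoxazol-4-yl)oxy]-6-methylphenol | COc1cc(OCc2ccccc2)c(Oc2cc(OC)c(C)c3onc(C)c23)c(O)c1C | intermediate |
| 27 | 2-[3-hydroxy-2-(1-iminoethyl)-5-methoxy-4-methylphenoxy]-5-methoxy-4-methylbenzene-1,3-diol | CC(=N)c1c(O)c(C)c(OC)cc1Oc1c(O)cc(OC)c(C)c1O | intermediate |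
| 28 | 1-[2-(2,6-dihydroxy-4-methoxy-3-methylphenoxy)-6-hydroxy-4-methoxy-3-methylphenyl]ethanone | CC(=O)c1c(O)c(C)c(OC)cc1Oc1c(O)cc(OC)c(C)c1O | intermediate |
| 29 | leprolomin | COc1cc(Oc2c(O)c(C)c(OC)c(C(C)=O)c2O)c(C(C)=O)c(O)c1C | target |

## Step count and risks

Total step count: 14.
Longest linear sequence: 11 (steps 1–7, 10, 12, 13, 14).

**Step 12.**
- *What may go wrong:* the vinylogous-ester character of the 3-benzyloxycyclobutenone may delay the 4π opening. The electron-rich vinylketene may also be captured too slowly by the volatile ynol ether, so that ketene dimerisation and acylation of the product phenol take over.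
- *Fallback:* it sets out from 18 and comes back at 28.
  - Compound 18 is heated with 1-(triisopropylsilyloxy)prop-1-yne F1, made from propyne with n-BuLi, t-BuOOLi and then TIPSOTf. A silyl ynol ether is a non-volatile and more nucleophilic ketenophile, and it should give silyl ether F2 at lower temperature.
  - The methyl group is then placed by exchange of protecting groups. BnBr and K2CO3 in DMF convert C2'–OH into bis(benzyl) ether F3. TBAF in THF frees the C4' phenol F4. MeI and K2CO3 in acetone give methyl ether F5.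
  - Hydrogenolysis and hydrolysis of F5 under the conditions of step 13 lead through 27 to 28.

**Step 10.**
- *What may go wrong:* the benzyl ynol ether may be lost by sigmatropic rearrangement or polymerisation before it meets the ketene. The aryloxyketene may also condense with itself.
- *Fallback:* it sets out from 9 and comes back at 28.
  - Propan-2-ol and 11 are taken, in the manner of steps 8 and 9, through (E)-1,2-dichlorovinyl isopropyl ether F6 to isopropoxyethyne F7. This ynol ether has no aryl ring for a sigmatropic escape and can be distilled.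
  - Ketene 17, generated from 9 as before, is trapped by F7 to give isopropoxycyclobutenone F8. Benzannulation of F8 with 21 gives isopropyl ether F9.
  - BCl3 in CH2Cl2 at −78 → 0 °C removes the secondary alkyl ether and spares the methyl ethers, which gives diol F10.
  - Hydrogenolysis of the N–O bond and hydrolysis as in step 13 lead through 27 to 28.

**Step 14.**
- *What may go wrong:* O-acetylation may fail to equilibrate to carbon. A second acylation may also occur at the lone C–H of ring A.
- *Fallback:* it sets out from 26 and comes back at 29. The ketone is brought in by cross-coupling.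
  - NIS in MeCN at 0 °C iodinates C5', para to the free hydroxyl, to give aryl iodide F11.
  - Stille coupling with tributyl(1-ethoxyvinyl)stannane (PdCl2(PPh3)2, toluene, 100 °C) gives enol ether F12, and dilute HCl in THF gives methyl ketone F13.
  - H2 over Pd/C followed by aqueous HCl leads through ketimine F14 to 29.

## Further compounds

F1 | step 12 | 1-(triisopropylsilyloxy)prop-1-yne | CC#CO[Si](C(C)C)(C(C)C)C(C)C
F2 | step 12 | 3-(benzyloxy)-2-[(6-methoxy-3,7-dimethyl-1,2-benzoxazol-4-yl)oxy]-6-methyl-5-(triisopropylsilyloxy)phenol | Cc1c(O)c(Oc2cc(OC)c(C)c3onc(C)c23)c(OCc2ccccc2)cc1O[Si](C(C)C)(C(C)C)C(C)C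
F3 | step 12 | 4-[2,6-bis(benzyloxy)-3-methyl-4-(triisopropylsilyloxy)phenoxy]-6-methoxy-3,7-dimethyl-1,2-benzoxazole | Cc1c(OCc2ccccc2)c(Oc2cc(OC)c(C)c3onc(C)c23)c(OCc2ccccc2)cc1O[Si](C(C)C)(C(C)C)C(C)C
F4 | step 12 | 3,5-bis(benzyloxy)-4-[(6-methoxy-3,7-dimethyl-1,2-benzoxazol-4-yl)oxy]-2-methylphenol | Cc1c(OCc2ccccc2)c(Oc2cc(OC)c(C)c3onc(C)c23)c(OCc2ccccc2)cc1O
F5 | step 12 | 4-[2,6-bis(benzyloxy)-4-methoxy-3-methylphenoxy]-6-methoxy-3,7-dimethyl-1,2-benzoxazole | Cc1c(OCc2ccccc2)c(Oc2cc(OC)c(C)c3onc(C)c23)c(OCc2ccccc2)cc1OC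
F6 | step 10 | 2-{[(E)-1,2-dichloroethenyl]oxy}propane | Cl/C=C(/Cl)OC(C)C
F7 | step 10 | 2-(ethynyloxy)propane (isopropoxyethyne) | C#COC(C)C
F8 | step 10 | 4-[(6-methoxy-3,7-dimethyl-1,2-benzoxazol-4-yl)oxy]-3-(propan-2-yloxy)cyclobut-2-en-1-one, racemic | O=C1C=C(OC(C)C)C1Oc1cc(OC)c(C)c2onc(C)c12
F9 | step 10 | 5-methoxy-2-[(6-methoxy-3,7-dimethyl-1,2-benzoxazol-4-yl)oxy]-6-methyl-3-(propan-2-yloxy)phenol | COc1cc(OC(C)C)c(Oc2cc(OC)c(C)c3onc(C)c23)c(O)c1C
F10 | step 10 | 5-methoxy-2-[(6-methoxy-3,7-dimethyl-1,2-benzoxazol-4-yl)oxy]-4-methylbenzene-1,3-diol | COc1cc(O)c(Oc2cc(OC)c(C)c3onc(C)c23)c(O)c1C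
F11 | step 14 | 3-(benzyloxy)-4-iodo-5-methoxy-2-[(6-methoxy-3,7-dimethyl-1,2-benzoxazol-4-yl)oxy]-6-methylphenol | COc1c(I)c(OCc2ccccc2)c(Oc2cc(OC)c(C)c3onc(C)c23)c(O)c1C
F12 | step 14 | 3-(benzyloxy)-4-(1-ethoxyethenyl)-5-methoxy-2-[(6-methoxy-3,7-dimethyl-1,2-benzoxazol-4-yl)oxy]-6-methylphenol | COc1c(C(=C)OCC)c(OCc2ccccc2)c(Oc2cc(OC)c(C)c3onc(C)c23)c(O)c1C
F13 | step 14 | 1-{2-(benzyloxy)-4-hydroxy-6-methoxy-3-[(6-methoxy-3,7-dimethyl-1,2-benzoxazol-4-yl)oxy]-5-methylphenyl}ethanone | COc1c(C(C)=O)c(OCc2ccccc2)c(Oc2cc(OC)c(C)c3onc(C)c23)c(O)c1C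
F14 | step 14 | 1-{2,4-dihydroxy-3-[3-hydroxy-2-(1-iminoethyl)-5-methoxy-4-methylphenoxy]-6-methoxy-5-methylphenyl}ethanone | CC(=N)c1c(O)c(C)c(OC)cc1Oc1c(O)c(C)c(OC)c(C(C)=O)c1O
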